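A turn of the enzyme cannot give target without spending one starting material and one second substrate, so, with idle adduct counted as second substrate, both are used at one rate, and dividing one rate by the other takes time out of the matter.

    starting material + free enzyme ⇌ first complex (K1 = 520 L mol⁻¹, k1 = 2.4 × 10⁶ L mol⁻¹ s⁻¹)
    first complex ⇌ loaded enzyme + first product (K2 = 0.0048 M, k2 = 11000 s⁻¹)
    second substrate + first product ⇌ idle adduct, settled at all times (K3 = 630 L mol⁻¹)
    second substrate + loaded enzyme ⇌ second complex (K4 = 700 L mol⁻¹, k4 = 7.6 × 10⁶ L mol⁻¹ s⁻¹)
    scavenger + first product → scavenged by-product (k5 = 19 L mol⁻¹ s⁻¹)
    second complex → free enzyme + target (k6 = 650 s⁻¹)

starting material 5.0 mM; second substrate 0.900 equiv; scavenger 1.20 equiv; free enzyme 0.0071 mol%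

- for first product the idle adduct is counted in
- charge of starting material (flask): 5.0 mM

1. apparent order in free enzyme when 50 % of the starting material are converted (percent change of the rate of making target for one percent more free enzyme charged)
2. apparent order in second substrate when 50 % of the starting material are converted (percent change of the rate of making target for one percent more second substrate charged)

Two chemists stand at this board. The first looks at the enzyme: 3.55 × 10⁻⁴ mM of it against 5.0 mM of starting material, so he counts as many rounds as there is catalyst, an order of one in free enzyme. For second substrate he takes the binding step and the step that releases target. In that pair, loaded enzyme and second complex stand equal at 1.51 mM of second substrate. At 50 % conversion, 2.50 mM is gone from a charge of 4.50 mM, which leaves 2.00 mM, idle adduct counted in. That is above the equal level, so he says one percent more moves the rate by 0.431 percent, an order below one.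

The second chemist objects that the question changes the charge, not what is left. Second substrate is the limiting reagent, and at a given conversion the same 2.50 mM goes from any charge, so every extra bit charged lands on top of the 2.00 mM remaining. She names this the leverage: the charge of second substrate divided by what is left of it at the moment looked at, here 2.25. One percent on the charge is 2.25 percent on what is left.

My own reckoning multiplies the two and gets 0.970. It stops there, for it counts what is left as free, and some of that sits as idle adduct.

The forecast stands on her side and goes further than I do: 1.1 for second substrate, above my figure, and 0.86 for free enzyme, in its words “More enzyme means less scavenging and more inhibition”.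

The flask gives 1.3 for second substrate, above the forecast, and 0.86 for free enzyme, as forecast. After 20.0 s, with target at 48.8 %, free second substrate stood at 30.2 % of its charge beside 0.700 mM of idle adduct. Divided by the leverage, the order reads 0.586 per percent of what is left, above the first chemist's 0.431. His view, which takes what is left for the charge, fits the early run better: after 4.00 s, with target at 12.0 %, the leverage is 1.15, less than the 2.25 at 50 % conversion.

The numbers of this flask are invented, and the outcome is calculated.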